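**Plan**

- Retrosynthesis: cut the C9 tiglate, then the ring bond C9–C10 (Ni/Cr addition of a C10 alkenyl iodide to a C9 aldehyde), C1=C10 (iodo-Wittig), the 2,3-oxirane, C3–C4 (Stille), the C8 ester, C11=C13 (Horner–Wadsworth–Emmons) and C7–C11. What remains is a 7,8-cis-epoxy C6 carbinol made from (Z)-3-iodobut-2-enal and a silyl propargyl ether (C6–C7).
- Forward: the chain C15/C4–C9 is built first. The lactone ring is closed at C7–C11 at the lactol-ether oxidation level, then oxidised and methylenated. The C1–C3 arm and the second oxirane follow, and the ten-membered ring is closed last at C9–C10.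
- Enabling feature: in the γ-lactone ring (O6–C6–C7–C11–C12), C11 sits on C7 cis to O6 and anti to the oxygen on C8. A C11 carbanion tethered to O6 can therefore open a 7,8-cis-oxirane at C7 from the back (5-exo-tet), inverting C7 and leaving the oxirane oxygen as the C8 hydroxyl.
- Stereochemistry: C6 from ligand-controlled alkynylation; C7/C8 from hydroxyl-directed threo epoxidation of the Z-allylic alcohol followed by inversion at C7; C2/C3 and the side chain from Sharpless epoxidations (side chain with anti acetolysis); C9 from ligand-controlled ring closure.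

Key step: step 7

Remark: atoms are numbered as in germacranolides (ring C1–C10, lactone carbonyl C12 on C11, exocyclic methylene C13, ester carbon C14, ring methyl C15); the target is then (2R,3S,6R,7R,8S,9S) with a (2S,3S) side chain. TBDPS = tert-butyl(diphenyl)silyl.
Remark: in the two ligand-controlled additions (steps 3 and 21) the ligand antipode meant is the one that directs the nucleophile to the Si face of the aldehyde.

Step 1
Reactants: 1 but-2-yn-1-ol
Product: 2 (2Z)-3-iodobut-2-en-1-ol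
Conditions: NaAlH2(OCH2CH2OMe)2 (Red-Al), THF, 0 → 25 °C; then I2, −78 °C
Reagents that add atoms: iodine, II
Why: Hydroxyl-directed trans-hydroalumination places aluminium on C3 cis to the carbinol carbon and iodinolysis proceeds with retention, so the Z-iodoalkene should form stereospecifically (hydroalumination–iodination of a propargylic alcohol).

Step 2
Reactants: 2 (2Z)-3-iodobut-2-en-1-ol
Product: 3 (2Z)-3-iodobut-2-enal
Conditions: MnO2, CH2Cl2, 25 °C
Reagents that add atoms: none
Why: MnO2 oxidises the allylic alcohol chemoselectively to the enal without touching the iodoalkene or its geometry (allylic oxidation).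

Step 3
Reactants: 3 (2Z)-3-iodobut-2-enal; 4 tert-butyl(diphenyl)(prop-2-yn-1-yloxy)silane
Product: 5 (4R)-propargylic alcohol
Conditions: ZnMe2, (S,S)-ProPhenol (20 mol %), Ph3P=O (40 mol %), toluene, 0 °C
Reagents that add atoms: none
Why: The alkynylzinc species formed from 4 and ZnMe2 adds 1,2 to the enal under the ProPhenol ligand, which directs attack to the Si face and should set C6 as R (catalytic asymmetric alkynylation of an aldehyde).

Step 4
Reactants: 5 (4R)-propargylic alcohol
Product: 6 (2Z,4S,5Z)-dienol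
Conditions: H2 (1 atm), Pd/CaCO3 poisoned with Pb(OAc)2 (Lindlar catalyst), quinoline, EtOAc, 25 °C
Reagents that add atoms: none
Why: Syn delivery of hydrogen on the poisoned palladium surface gives the Z-alkene, and quinoline with uptake limited to one equivalent should spare the iodoalkene (Lindlar semihydrogenation).

Step 5
Reactants: 6 (2Z,4S,5Z)-dienol
Product: 7 7,8-cis-epoxy C6 carbinol
Conditions: mCPBA, NaHCO3, CH2Cl2, 0 °C
Reagents that add atoms: 3-chloroperoxybenzoic acid, OOC(=O)c1cccc(Cl)c1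
Why: In the allylic-strain-minimised conformer of the Z-allylic alcohol the hydroxyl hydrogen-bonds the peracid and delivers oxygen to give the threo epoxy alcohol, while the electron-poor iodoalkene is not attacked (hydroxyl-directed Prilezhaev epoxidation).

Step 6
Reactants: 7 7,8-cis-epoxy C6 carbinol; 8 diethyl (2,2-diethoxyethyl)phosphonate
Product: 9 mixed acetal carrying the phosphonate on O6
Conditions: PPTS (cat.), toluene, 4 Å MS, 60 °C
Reagents that add atoms: none
Why: Acid-catalysed acetal exchange with removal of ethanol installs the phosphonoacetaldehyde unit on O6 as a mixed acetal, and the electron-poor, doubly oxygen-flanked oxirane should survive pyridinium catalysis (transacetalisation).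

Step 7
Reactants: 9 mixed acetal carrying the phosphonate on O6
Product: 10 2-ethoxy-3-phosphono-oxolane with free C8 hydroxyl
Conditions: LiN(iPr)2, THF, −78 °C; BF3·OEt2, −78 → −40 °C; aq. NaHCO3
Reagents that add atoms: none
Why: Proposed new method: deprotonation of the phosphonate methylene gives a P-stabilised sp3 carbanion on C11 that opens the BF3-activated oxirane at C7 in an SN2 manner; the closest known reaction types are the BF3-promoted opening of epoxides by α-lithio phosphonates, the Stork epoxynitrile cyclization and, for the tether, the Ueno–Stork haloacetal cyclization. The oxolane ring (O6–C12–C11–C7–C6) closes in the 5-exo-tet mode, attack at C8 being 6-endo. C7 is set by inversion at the oxirane carbon while C6 and C8 are untouched, so the cis relation of the C5 and C8 branches and the free C8 hydroxyl follow stereospecifically; the C11 and C12 epimers are inconsequential because both centres become trigonal later. The acetal oxidation level is chosen because an ester enolate tethered at O6 would have to close 5-(enolendo)-exo-tet and would O-alkylate instead, a constraint the non-enolate carbanion does not have. The step needs alkylation to outrun β-loss of alkoxide from the lithiated acetal, and C7 over C8 regioselectivity; low temperature, Lewis-acid activation of the oxirane and the exo trajectory are meant to secure both.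

Step 8
Reactants: 11 (2E)-2-methylbut-2-en-1-ol
Product: 12 [(2R,3R)-2,3-dimethyloxiran-2-yl]methanol
Conditions: Ti(OiPr)4 (10 mol %), D-(−)-diethyl tartrate (12 mol %), t-BuOOH, 4 Å MS, CH2Cl2, −20 °C
Reagents that add atoms: tert-butyl hydroperoxide, CC(C)(C)OO
Why: The Ti(OiPr)4–tartrate complex delivers the peroxide oxygen to one face of the E-allylic alcohol, D-(−)-tartrate giving the (2R,3R) oxirane (Sharpless asymmetric epoxidation).

Step 9
Reactants: 12 [(2R,3R)-2,3-dimethyloxiran-2-yl]methanol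
Product: 13 (2S,3R)-2,3-dimethyloxirane-2-carboxylic acid
Conditions: RuCl3 (2 mol %), NaIO4, CCl4/MeCN/H2O, 25 °C
Reagents that add atoms: water, O
Why: RuO4 generated in situ oxidises the primary alcohol through the aldehyde hydrate to the acid without opening the trisubstituted oxirane (ruthenium-catalysed periodate oxidation).

Step 10
Reactants: 13 (2S,3R)-2,3-dimethyloxirane-2-carboxylic acid
Product: 14 (2S,3S)-3-acetoxy-2-hydroxy-2-methylbutanoic acid
Conditions: AcOH, NaOAc, 60 °C
Reagents that add atoms: acetic acid, CC(=O)O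
Why: Acetate opens the glycidic acid at C3, the carbon remote from the carboxyl group, with inversion, which should convert the trans-oxirane into the (2S,3S) acetoxy hydroxy acid (regioselective SN2 acetolysis of an epoxide).

Step 11
Reactants: 10 2-ethoxy-3-phosphono-oxolane with free C8 hydroxyl; 14 (2S,3S)-3-acetoxy-2-hydroxy-2-methylbutanoic acid
Product: 15 C8 ester of the oxolane
Conditions: DCC, DMAP (cat.), CH2Cl2, 0 → 25 °C
Reagents that add atoms: none
Why: Carbodiimide activation acylates the secondary C8 hydroxyl, the tertiary hydroxyl of 14 being too hindered to compete (Steglich esterification).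

Step 12
Reactants: 15 C8 ester of the oxolane
Product: 17 α-phosphono γ-lactone, via lactol 16 (not isolated)
Conditions: CrO3, H2SO4, H2O/acetone, 0 °C
Reagents that add atoms: water, O
Why: Aqueous acid hydrolyses the 2-ethoxyoxolane to the lactol, which chromic acid oxidises to the γ-lactone while the silyl ether, tertiary alcohol, esters and iodoalkene should persist (Jones oxidation of a lactol ether).

Step 13
Reactants: 17 α-phosphono γ-lactone
Product: 18 α-methylene γ-lactone
Conditions: K2CO3, aq. CH2O (37 %), THF, 0 °C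
Reagents that add atoms: formaldehyde, C=O
Why: The lactone-stabilised phosphonate carbanion adds to formaldehyde and expels diethyl phosphate, so the C11=C13 methylidene forms regiospecifically and the C11 stereocentre disappears (Horner–Wadsworth–Emmons olefination).

Step 14
Reactants: 19 prop-2-yn-1-ol
Product: 20 (2Z)-3-(tributylstannyl)prop-2-en-1-ol
Conditions: LiAlH4, THF, 0 → 25 °C; then Bu3SnCl, −78 → 0 °C
Reagents that add atoms: tributyltin chloride, CCCC[Sn](Cl)(CCCC)CCCC
Why: trans-Hydroalumination of the propargylic alkoxide places aluminium on C3 cis to the hydroxymethyl group and transmetalation to tin proceeds with retention, giving the Z-stannane (hydroalumination–stannylation).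

Step 15
Reactants: 18 α-methylene γ-lactone; 20 (2Z)-3-(tributylstannyl)prop-2-en-1-ol
Product: 21 (1Z,3Z)-dienol
Conditions: Pd2(dba)3 (5 mol %), AsPh3, CuI, DMF, 25 °C
Reagents that add atoms: none
Why: Copper-assisted Stille coupling joins the two sp2 carbons C3 and C4 with retention at both partners and should leave the Michael-acceptor lactone untouched at room temperature (Stille cross-coupling).

Step 16
Reactants: 21 (1Z,3Z)-dienol
Product: 22 2,3-cis-epoxy alcohol
Conditions: Ti(OiPr)4 (1.2 equiv), D-(−)-diethyl tartrate (1.5 equiv), t-BuOOH, 4 Å MS, CH2Cl2, −20 °C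
Reagents that add atoms: tert-butyl hydroperoxide, CC(C)(C)OO
Why: The primary allylic hydroxyl directs the titanium-bound peroxide to the 2,3-alkene only and D-(−)-tartrate delivers oxygen to the face that gives the (2R,3S) cis-oxirane, a full equivalent of the Ti(OiPr)4–tartrate complex being used because the α-hydroxy ester also binds titanium (Sharpless asymmetric epoxidation).

Step 17
Reactants: 22 2,3-cis-epoxy alcohol
Product: 23 epoxy aldehyde
Conditions: Dess–Martin periodinane, NaHCO3, CH2Cl2, 0 → 25 °C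
Reagents that add atoms: none
Why: Buffered periodinane oxidises the primary epoxy alcohol to the aldehyde under neutral conditions that should neither epimerise nor open the oxirane (Dess–Martin oxidation).

Step 18
Reactants: 23 epoxy aldehyde
Product: 24 (Z)-α-iodo enoate
Conditions: Ph3P=CHCO2Me, N-iodosuccinimide, CH2Cl2, −20 °C; then 23, −20 → 25 °C
Reagents that add atoms: methyl (triphenyl-λ5-phosphanylidene)acetate, COC(=O)C=P(c1ccccc1)(c1ccccc1)c1ccccc1; N-iodosuccinimide, O=C1CCC(=O)N1I
Why: The iodo ylide formed in the flask from the stabilised ylide and N-iodosuccinimide olefinates the aldehyde with the ester trans to C2, which is the Z-configured α-iodo enoate needed for C10 (Wittig reaction of a stabilised ylide).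

Step 19
Reactants: 24 (Z)-α-iodo enoate
Product: 25 C9 primary alcohol
Conditions: HF·pyridine, pyridine, THF, 0 → 25 °C
Reagents that add atoms: none
Why: Pyridine-buffered hydrogen fluoride cleaves the silyl ether and should neither open an oxirane nor migrate the C8 ester (fluoride desilylation).

Step 20
Reactants: 25 C9 primary alcohol
Product: 26 C9 aldehyde
Conditions: Dess–Martin periodinane, NaHCO3, CH2Cl2, 0 °C
Reagents that add atoms: none
Why: Neutral periodinane oxidation gives the epimerisable α-acyloxy aldehyde, which is used at once (Dess–Martin oxidation).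

Step 21
Reactants: 26 C9 aldehyde
Product: 27 ten-membered C9 alcohol
Conditions: CrCl2 (10 equiv), NiCl2 (10 mol %), chiral oxazoline–sulfonamide ligand, Et3N, THF, 0.002 M, 25 °C
Reagents that add atoms: none
Why: Nickel-catalysed conversion of the C10 alkenyl iodide into an alkenyl–CrCl2 species and its intramolecular addition to the C9 aldehyde at high dilution closes the ten-membered ring with retention of the alkene geometry, the chiral ligand on chromium directing attack to the Si face so that C9 should be S (Nozaki–Hiyama–Kishi reaction).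

Step 22
Reactants: 27 ten-membered C9 alcohol
Product: 28 CNP0202690.1
Conditions: tigloyl chloride, DMAP, pyridine, CH2Cl2, 0 → 25 °C
Reagents that add atoms: (2E)-2-methylbut-2-enoyl chloride, C/C=C(\C)C(Cl)=O
Why: The acyl chloride with DMAP acylates the secondary C9 hydroxyl while the tertiary hydroxyl is inert, and the E geometry of the tigloyl group is retained (DMAP-catalysed esterification).

**Compound list**

1 | but-2-yn-1-ol | CC#CCO | starting material
2 | (2Z)-3-iodobut-2-en-1-ol | C/C(I)=C/CO | intermediate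
3 | (2Z)-3-iodobut-2-enal | C/C(I)=C/C=O | intermediate
4 | tert-butyl(diphenyl)(prop-2-yn-1-yloxy)silane | C#CCO[Si](c1ccccc1)(c1ccccc1)C(C)(C)C | starting material
5 | (2Z,4R)-7-(TBDPS-oxy)-2-iodohept-2-en-5-yn-4-ol | C/C(I)=C/[C@@H](O)C#CCO[Si](c1ccccc1)(c1ccccc1)C(C)(C)C | intermediate
6 | (2Z,4S,5Z)-7-(TBDPS-oxy)-2-iodohepta-2,5-dien-4-ol | C/C(I)=C/[C@@H](O)/C=C\CO[Si](c1ccccc1)(c1ccccc1)C(C)(C)C | intermediate
7 | (1R,2Z)-1-[(2S,3R)-3-(TBDPS-oxymethyl)oxiran-2-yl]-3-iodobut-2-en-1-ol | C/C(I)=C/[C@@H](O)[C@@H]1O[C@@H]1CO[Si](c1ccccc1)(c1ccccc1)C(C)(C)C | intermediate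
8 | diethyl (2,2-diethoxyethyl)phosphonate | CCOC(OCC)CP(=O)(OCC)OCC | starting material
9 | diethyl [2-ethoxy-2-({(1R,2Z)-1-[(2S,3R)-3-(TBDPS-oxymethyl)oxiran-2-yl]-3-iodobut-2-en-1-yl}oxy)ethyl]phosphonate (both acetal epimers) | C/C(I)=C/[C@@H](OC(OCC)CP(=O)(OCC)OCC)[C@@H]1O[C@@H]1CO[Si](c1ccccc1)(c1ccccc1)C(C)(C)C | intermediate
10 | diethyl {(4S,5S)-4-[(1S)-2-(TBDPS-oxy)-1-hydroxyethyl]-2-ethoxy-5-[(1Z)-2-iodoprop-1-en-1-yl]oxolan-3-yl}phosphonate (epimers at oxolane C2 and C3) | CCOC1O[C@H](/C=C(/C)I)[C@H]([C@H](O)CO[Si](c2ccccc2)(c2ccccc2)C(C)(C)C)C1P(=O)(OCC)OCC | intermediate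
11 | (2E)-2-methylbut-2-en-1-ol | C/C=C(\C)CO | starting material
12 | [(2R,3R)-2,3-dimethyloxiran-2-yl]methanol | OC[C@@]1(C)O[C@@H]1C | intermediate
13 | (2S,3R)-2,3-dimethyloxirane-2-carboxylic acid | OC(=O)[C@@]1(C)O[C@@H]1C | intermediate
14 | (2S,3S)-3-acetoxy-2-hydroxy-2-methylbutanoic acid | OC(=O)[C@@](C)(O)[C@H](C)OC(C)=O | intermediate
15 | (1S)-2-(TBDPS-oxy)-1-{(2S,3R)-4-(diethoxyphosphoryl)-5-ethoxy-2-[(1Z)-2-iodoprop-1-en-1-yl]oxolan-3-yl}ethyl (2S,3S)-3-acetoxy-2-hydroxy-2-methylbutanoate (epimers at oxolane C4 and C5) | CCOC1O[C@H](/C=C(/C)I)[C@H]([C@H](OC(=O)[C@@](C)(O)[C@H](C)OC(C)=O)CO[Si](c2ccccc2)(c2ccccc2)C(C)(C)C)C1P(=O)(OCC)OCC | intermediate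
16 | (1S)-2-(TBDPS-oxy)-1-{(2S,3R)-4-(diethoxyphosphoryl)-5-hydroxy-2-[(1Z)-2-iodoprop-1-en-1-yl]oxolan-3-yl}ethyl (2S,3S)-3-acetoxy-2-hydroxy-2-methylbutanoate (lactol) | CCOP(=O)(OCC)C1C(O)O[C@H](/C=C(/C)I)[C@@H]1[C@H](OC(=O)[C@@](C)(O)[C@H](C)OC(C)=O)CO[Si](c2ccccc2)(c2ccccc2)C(C)(C)C | intermediate
17 | (1S)-2-(TBDPS-oxy)-1-{(2S,3R)-4-(diethoxyphosphoryl)-2-[(1Z)-2-iodoprop-1-en-1-yl]-5-oxooxolan-3-yl}ethyl (2S,3S)-3-acetoxy-2-hydroxy-2-methylbutanoate (epimers at oxolane C4) | CCOP(=O)(OCC)C1C(=O)O[C@H](/C=C(/C)I)[C@@H]1[C@H](OC(=O)[C@@](C)(O)[C@H](C)OC(C)=O)CO[Si](c2ccccc2)(c2ccccc2)C(C)(C)C | intermediate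
18 | (1S)-2-(TBDPS-oxy)-1-{(2S,3R)-2-[(1Z)-2-iodoprop-1-en-1-yl]-4-methylidene-5-oxooxolan-3-yl}ethyl (2S,3S)-3-acetoxy-2-hydroxy-2-methylbutanoate | C=C1C(=O)O[C@H](/C=C(/C)I)[C@@H]1[C@H](OC(=O)[C@@](C)(O)[C@H](C)OC(C)=O)CO[Si](c2ccccc2)(c2ccccc2)C(C)(C)C | intermediate
19 | prop-2-yn-1-ol | C#CCO | starting material
20 | (2Z)-3-(tributylstannyl)prop-2-en-1-ol | OC/C=C\[Sn](CCCC)(CCCC)CCCC | intermediate
21 | (1S)-2-(TBDPS-oxy)-1-{(2R,3R)-2-[(1Z,3Z)-5-hydroxy-2-methylpenta-1,3-dien-1-yl]-4-methylidene-5-oxooxolan-3-yl}ethyl (2S,3S)-3-acetoxy-2-hydroxy-2-methylbutanoate | C=C1C(=O)O[C@H](/C=C(/C)\C=C/CO)[C@@H]1[C@H](OC(=O)[C@@](C)(O)[C@H](C)OC(C)=O)CO[Si](c2ccccc2)(c2ccccc2)C(C)(C)C | intermediate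
22 | (1S)-2-(TBDPS-oxy)-1-{(2R,3R)-2-{(1Z)-2-[(2S,3R)-3-(hydroxymethyl)oxiran-2-yl]prop-1-en-1-yl}-4-methylidene-5-oxooxolan-3-yl}ethyl (2S,3S)-3-acetoxy-2-hydroxy-2-methylbutanoate | C=C1C(=O)O[C@H](/C=C(/C)[C@@H]2O[C@@H]2CO)[C@@H]1[C@H](OC(=O)[C@@](C)(O)[C@H](C)OC(C)=O)CO[Si](c3ccccc3)(c3ccccc3)C(C)(C)C | intermediate
23 | (1S)-2-(TBDPS-oxy)-1-{(2R,3R)-2-{(1Z)-2-[(2S,3S)-3-formyloxiran-2-yl]prop-1-en-1-yl}-4-methylidene-5-oxooxolan-3-yl}ethyl (2S,3S)-3-acetoxy-2-hydroxy-2-methylbutanoate | C=C1C(=O)O[C@H](/C=C(/C)[C@@H]2O[C@@H]2C=O)[C@@H]1[C@H](OC(=O)[C@@](C)(O)[C@H](C)OC(C)=O)CO[Si](c3ccccc3)(c3ccccc3)C(C)(C)C | intermediate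
24 | (1S)-2-(TBDPS-oxy)-1-{(2R,3R)-2-{(1Z)-2-[(2S,3R)-3-[(1Z)-2-iodo-3-methoxy-3-oxoprop-1-en-1-yl]oxiran-2-yl]prop-1-en-1-yl}-4-methylidene-5-oxooxolan-3-yl}ethyl (2S,3S)-3-acetoxy-2-hydroxy-2-methylbutanoate | C=C1C(=O)O[C@H](/C=C(/C)[C@@H]2O[C@@H]2/C=C(/C(=O)OC)I)[C@@H]1[C@H](OC(=O)[C@@](C)(O)[C@H](C)OC(C)=O)CO[Si](c3ccccc3)(c3ccccc3)C(C)(C)C | intermediate
25 | (1S)-2-hydroxy-1-{(2R,3R)-2-{(1Z)-2-[(2S,3R)-3-[(1Z)-2-iodo-3-methoxy-3-oxoprop-1-en-1-yl]oxiran-2-yl]prop-1-en-1-yl}-4-methylidene-5-oxooxolan-3-yl}ethyl (2S,3S)-3-acetoxy-2-hydroxy-2-methylbutanoate | C=C1C(=O)O[C@H](/C=C(/C)[C@@H]2O[C@@H]2/C=C(/C(=O)OC)I)[C@@H]1[C@H](OC(=O)[C@@](C)(O)[C@H](C)OC(C)=O)CO | intermediate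
26 | (1S)-2-oxo-1-{(2R,3R)-2-{(1Z)-2-[(2S,3R)-3-[(1Z)-2-iodo-3-methoxy-3-oxoprop-1-en-1-yl]oxiran-2-yl]prop-1-en-1-yl}-4-methylidene-5-oxooxolan-3-yl}ethyl (2S,3S)-3-acetoxy-2-hydroxy-2-methylbutanoate | C=C1C(=O)O[C@H](/C=C(/C)[C@@H]2O[C@@H]2/C=C(/C(=O)OC)I)[C@@H]1[C@H](OC(=O)[C@@](C)(O)[C@H](C)OC(C)=O)C=O | intermediate
27 | methyl (1(10)E,2R,3S,4Z,6R,7R,8S,9S)-8-{[(2S,3S)-3-acetoxy-2-hydroxy-2-methylbutanoyl]oxy}-2,3-epoxy-9-hydroxy-12-oxogermacra-1(10),4,11(13)-trien-6,12-olid-14-oate | C=C1C(=O)O[C@@H]2/C=C(/C)[C@@H]3O[C@@H]3/C=C(/C(=O)OC)[C@H](O)[C@@H](OC(=O)[C@@](C)(O)[C@H](C)OC(C)=O)[C@H]12 | intermediate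
28 | CNP0202690.1, the 9-O-tigloyl ester of 27 | C=C1C(=O)O[C@@H]2/C=C(/C)[C@@H]3O[C@@H]3/C=C(/C(=O)OC)[C@H](OC(=O)/C(C)=C/C)[C@@H](OC(=O)[C@@](C)(O)[C@H](C)OC(C)=O)[C@H]12 | target

**Count and risks**

Total step count: 22. Longest linear sequence: 18 steps (steps 1–7, 11–13 and 15–22).

Steps most likely to fail:

1. Step 7. The lithiated acetal phosphonate may lose alkoxide by β-elimination, or BF3 may ionise the mixed acetal or the allylic C6–O bond before the oxirane is opened. The fallback keeps the stereospecific SN2 logic but uses the long-established sulfone-carbanion alkylation of epoxides, which needs no Lewis acid, and a different way to the methylidene group. It sets out from 7: acetal exchange with (2,2-diethoxyethyl)sulfonylbenzene (PPTS) gives the sulfonyl mixed acetal F1. LiN(iPr)2 in THF (−78 → 0 °C) closes the oxolane, with the same inversion at C7, to the sulfone alcohol F2. Esterification with 14 (DCC, DMAP) gives the ester F3, and Jones oxidation gives the α-phenylsulfonyl lactone F4. SmI2 cleaves the C–S bond and the resulting enolate is trapped with dimethyl(methylidene)ammonium iodide to give the Mannich base F5. Quaternisation with MeI and elimination with NaHCO3 gives 18, where the route is rejoined.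

2. Step 21. Facial selectivity at C9 may be poor, because the substrate bias of the α-acyloxy aldehyde (Cornforth–Felkin sense) opposes the ligand, and oligomerisation may compete with closure of the medium ring. The fallback sets out from 26: ring closure without chiral ligand (CrCl2, NiCl2, DMSO/THF, high dilution) should follow the substrate bias and give the (9R) alcohol F6. Mitsunobu esterification of F6 with tiglic acid (PPh3, diisopropyl azodicarboxylate) installs the tiglate with inversion at C9 and gives 28 directly.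

3. Step 16. Epoxidation of the Z-allylic alcohol may be slow and poorly face-selective, and titanium alkoxides may open the bis-allylic oxirane once it has formed. The fallback sets out from 21 and returns at 22 without passing a new compound: an undirected organocatalytic dioxirane epoxidation (Shi epoxidation with the L-glucose-derived oxazolidinone ketone, KHSO5, K2CO3 buffer, MeCN/dimethoxymethane/H2O, −10 °C). Cis-disubstituted alkenes conjugated to a second π-system are its preferred substrates, and the 4,5-alkene is deactivated by the allylic lactone oxygen and shielded by its three substituents.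

**Further compounds**

F1 | step 7 | {2-ethoxy-2-({(1R,2Z)-1-[(2S,3R)-3-(TBDPS-oxymethyl)oxiran-2-yl]-3-iodobut-2-en-1-yl}oxy)ethyl}sulfonylbenzene | C/C(I)=C/[C@@H](OC(OCC)CS(=O)(=O)c1ccccc1)[C@@H]1O[C@@H]1CO[Si](c1ccccc1)(c1ccccc1)C(C)(C)C
F2 | step 7 | (1S)-2-(TBDPS-oxy)-1-{(2S,3S)-5-ethoxy-2-[(1Z)-2-iodoprop-1-en-1-yl]-4-(phenylsulfonyl)oxolan-3-yl}ethanol | CCOC1O[C@H](/C=C(/C)I)[C@H]([C@H](O)CO[Si](c2ccccc2)(c2ccccc2)C(C)(C)C)C1S(=O)(=O)c1ccccc1
F3 | step 7 | (2S,3S)-3-acetoxy-2-hydroxy-2-methylbutanoate of F2 at the C8 hydroxyl | CCOC1O[C@H](/C=C(/C)I)[C@H]([C@H](OC(=O)[C@@](C)(O)[C@H](C)OC(C)=O)CO[Si](c2ccccc2)(c2ccccc2)C(C)(C)C)C1S(=O)(=O)c1ccccc1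
F4 | step 7 | α-(phenylsulfonyl) γ-lactone corresponding to 17 | O=C1O[C@H](/C=C(/C)I)[C@H]([C@H](OC(=O)[C@@](C)(O)[C@H](C)OC(C)=O)CO[Si](c2ccccc2)(c2ccccc2)C(C)(C)C)C1S(=O)(=O)c1ccccc1
F5 | step 7 | α-[(dimethylamino)methyl] γ-lactone corresponding to 18 | CN(C)CC1C(=O)O[C@H](/C=C(/C)I)[C@@H]1[C@H](OC(=O)[C@@](C)(O)[C@H](C)OC(C)=O)CO[Si](c2ccccc2)(c2ccccc2)C(C)(C)C
F6 | step 21 | (9R) epimer of 27 | C=C1C(=O)O[C@@H]2/C=C(/C)[C@@H]3O[C@@H]3/C=C(/C(=O)OC)[C@@H](O)[C@@H](OC(=O)[C@@](C)(O)[C@H](C)OC(C)=O)[C@H]12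
F0 | step 16 | none | none
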